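The γ-lactone ring (O1–C2–C3–C4–C5) is read as a carbonylated tertiary vinyl carbinol: O1 on the quaternary C2 and the terminal carbon C4 of a vinyl group on the same atom are bridged by one molecule of CO. In one operation palladium ties CO to O1 and then closes the ring by joining C4 to the new carbonyl carbon C5. The precursor is an acyclic dibenzyl 2-hydroxy-2-vinyl-3-alkylsuccinate. Its two stereocentres (C2 and the adjacent C1') are set together by a catalytic syn-selective Mukaiyama aldol addition to a methionine-derived α-keto ester, whose methylthioethyl arm is the latent vinyl group. (R)-Malic acid enters last as its O-trifluoroacetyl anhydride.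

Key step: step 9

Atom labels: O1, C2 (quaternary), C3, C4 and C5 (carbonyl) are the lactone ring atoms; C1' is the side-chain carbon on C2 that carries the second carboxyl group.

Remark on the chemistry: the sense of induction of the copper catalyst in step 5 (si face of the keto ester, syn adduct) is assigned by analogy with pyruvate esters; the (R,R)-ligand would be used if the opposite sense were found.

Step 1
Reactants: 1 12-bromododecanoic acid; 2 benzyl alcohol
Product: 3 12-(benzyloxy)dodecanoic acid
Conditions: NaH (2.3 equiv), BnOH (1.2 equiv), THF/DMF, 0 °C to 60 °C; aq. HCl work-up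
Reagents that add atoms: none
Why: Williamson ether synthesis, in which the sodium carboxylate is inert and sodium benzyloxide displaces the primary bromide by SN2.

Step 2
Reactants: 3 12-(benzyloxy)dodecanoic acid; 4 2-methylpropane-2-thiol
Product: 5 S-tert-butyl 12-(benzyloxy)dodecanethioate
Conditions: DCC, DMAP (cat.), CH2Cl2, 0 °C to rt
Reagents that add atoms: none
Why: Steglich-type thioesterification through the O-acylisourea and the acylpyridinium ion, which the thiol intercepts.

Step 3
Reactants: 5 S-tert-butyl 12-(benzyloxy)dodecanethioate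
Product: 6 (Z)-{[12-(benzyloxy)-1-(tert-butylsulfanyl)dodec-1-en-1-yl]oxy}trimethylsilane
Conditions: LiN(iPr)2 (LDA, 1.1 equiv), THF, −78 °C; then Me3SiCl, −78 °C to rt; filtration under argon, used crude
Reagents that add atoms: chlorotrimethylsilane, C[Si](C)(C)Cl
Why: Kinetic enolisation of the thioester should place the chain trans to O–Li, and O-silylation then gives mainly the (Z)-silyl ketene thioacetal (enolate trapping); the aldol of step 5 is expected to be stereoconvergent with respect to this geometry.

Step 4
Reactants: 7 sodium 4-(methylsulfanyl)-2-oxobutanoate; 8 benzyl bromide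
Product: 9 benzyl 4-(methylsulfanyl)-2-oxobutanoate
Conditions: BnBr (1.0 equiv), DMF, rt
Reagents that add atoms: none
Why: SN2 O-alkylation of the carboxylate, which in DMF should be a far better nucleophile than the thioether when only one equivalent of benzyl bromide is used.

Step 5
Reactants: 6 (Z)-{[12-(benzyloxy)-1-(tert-butylsulfanyl)dodec-1-en-1-yl]oxy}trimethylsilane; 9 benzyl 4-(methylsulfanyl)-2-oxobutanoate
Product: 11 benzyl (2S,3S)-13-(benzyloxy)-3-[(tert-butylsulfanyl)carbonyl]-2-hydroxy-2-[2-(methylsulfanyl)ethyl]tridecanoate, via silyl ether 10 (not isolated)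
Conditions: Cu(OTf)2 (10 mol %), (S,S)-tBu-box [2,2'-(propane-2,2-diyl)bis((4S)-4-tert-butyl-4,5-dihydrooxazole), 11 mol %], THF, −78 °C; then 1 M HCl, THF, rt
Reagents that add atoms: none
Why: Catalytic enantioselective Mukaiyama aldol addition to an α-keto ester: the keto ester chelates divalent copper through both carbonyl oxygens, the tert-butyl groups of the ligand should leave the si face of the ketone open, and the open transition state should give the syn adduct, so that C2 (S) and C1' (S) are both set in this step under catalyst control.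

Step 6
Reactants: 11 benzyl (2S,3S)-13-(benzyloxy)-3-[(tert-butylsulfanyl)carbonyl]-2-hydroxy-2-[2-(methylsulfanyl)ethyl]tridecanoate
Product: 12 benzyl (2S,3S)-13-(benzyloxy)-3-[(tert-butylsulfanyl)carbonyl]-2-hydroxy-2-[2-(methanesulfinyl)ethyl]tridecanoate (both configurations at sulfur)
Conditions: NaIO4 (1.05 equiv), MeOH/THF/H2O, 0 °C to rt
Reagents that add atoms: sodium periodate, [Na+].[O-]I(=O)(=O)=O
Why: Periodate oxidation of a dialkyl sulfide should stop at the sulfoxide and leave the thioester, the esters and the tertiary alcohol untouched.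

Step 7
Reactants: 12 benzyl (2S,3S)-13-(benzyloxy)-3-[(tert-butylsulfanyl)carbonyl]-2-hydroxy-2-[2-(methanesulfinyl)ethyl]tridecanoate
Product: 13 benzyl (2S,3S)-13-(benzyloxy)-3-[(tert-butylsulfanyl)carbonyl]-2-ethenyl-2-hydroxytridecanoate
Conditions: degassed o-xylene, 145 °C
Reagents that add atoms: none
Why: Thermal syn-elimination of the methyl sulfoxide (Ei), in which only C3 offers a β-hydrogen, so the C3=C4 vinyl group is the only possible alkene and the quaternary C2 rules out its migration into conjugation.

Step 8
Reactants: 13 benzyl (2S,3S)-13-(benzyloxy)-3-[(tert-butylsulfanyl)carbonyl]-2-ethenyl-2-hydroxytridecanoate; 2 benzyl alcohol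
Product: 14 dibenzyl (2S,3S)-3-[10-(benzyloxy)decyl]-2-ethenyl-2-hydroxybutanedioate
Conditions: AgOCOCF3 (1.5 equiv), BnOH (10 equiv), THF, rt to 50 °C
Reagents that add atoms: none
Why: Silver-promoted thioester alcoholysis, in which thiophilic monovalent silver activates the S-tert-butyl thioester for acyl transfer to the large excess of benzyl alcohol while the oxo ester and the alkene are not touched.

Step 9
Reactants: 14 dibenzyl (2S,3S)-3-[10-(benzyloxy)decyl]-2-ethenyl-2-hydroxybutanedioate
Product: 16 benzyl (2S)-2-[(2S)-1,12-bis(benzyloxy)-1-oxododecan-2-yl]-5-oxooxolane-2-carboxylate, via alkoxycarbonylpalladium hydride 15 (not isolated)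
Conditions: Pd(dba)2 (5 mol %), 1,4-bis(diphenylphosphino)butane (dppb, 5 mol %), CO (40 bar), H2 (14 bar), 1,2-dimethoxyethane, 110 °C
Reagents that add atoms: carbon monoxide, [C-]#[O+]
Why: Palladium-catalysed cyclocarbonylation of a tertiary allylic alcohol (closest known type: Pd/diphosphine cyclocarbonylation of allylic alcohols to γ-butyrolactones): zerovalent palladium, CO and the O1–H bond give the alkoxycarbonylpalladium hydride 15 in which C5 is already bound to O1, the vinyl group inserts into Pd–H with palladium going to the terminal carbon C4, and C–C reductive elimination from the six-membered acyl–alkyl palladacycle forms the C4–C5 bond and thereby closes the lactone ring O1–C2–C3–C4–C5. The closure is formally 5-endo-trig, which is acceptable here because it runs through the metallacycle and not through direct attack on the alkene. No stereocentre is created: C2 and C1' come from step 5 and none of their bonds is broken. The step needs regioselectivity for C4 over C3 (γ- versus β-lactone), which the quaternary C2 next to C3 and the preference for the six-membered palladacycle should secure. It also needs chemoselectivity against ionisation of the tertiary allylic C–O bond and against hydrogenation of the vinyl group; the electron-withdrawing ester on C2 disfavours an allylpalladium cation, the CO-rich gas phase (H2 only sustains the hydride) disfavours hydrogenation, and the benzyl ester and ether groups should be inert to the homogeneous CO-ligated catalyst.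

Step 10
Reactants: 16 benzyl (2S)-2-[(2S)-1,12-bis(benzyloxy)-1-oxododecan-2-yl]-5-oxooxolane-2-carboxylate
Product: 17 (2S)-2-[(1S)-1-carboxy-11-hydroxyundecyl]-5-oxooxolane-2-carboxylic acid
Conditions: H2 (1 atm), Pd on carbon (10 % Pd/C), EtOAc/THF, rt
Reagents that add atoms: none
Why: Heterogeneous hydrogenolysis should cleave the two benzyl esters and the benzyl ether in one operation and leave the lactone and both stereocentres intact.

Step 11
Reactants: 18 (R)-malic acid
Product: 19 (3R)-2,5-dioxooxolan-3-yl 2,2,2-trifluoroacetate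
Conditions: (CF3CO)2O (excess, neat), 0 °C to rt; volatiles removed in vacuo, used directly
Reagents that add atoms: trifluoroacetic anhydride, O=C(OC(=O)C(F)(F)F)C(F)(F)F
Why: O-Trifluoroacetylation and cyclodehydration through the mixed anhydride give the activated cyclic anhydride without touching the C–O stereocentre.

Step 12
Reactants: 17 (2S)-2-[(1S)-1-carboxy-11-hydroxyundecyl]-5-oxooxolane-2-carboxylic acid; 19 (3R)-2,5-dioxooxolan-3-yl 2,2,2-trifluoroacetate
Product: 21 (2S)-2-[(1S)-1-carboxy-11-{[(2R)-3-carboxy-2-hydroxypropanoyl]oxy}undecyl]-5-oxooxolane-2-carboxylic acid, via trifluoroacetate ester 20 (not isolated)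
Conditions: 19 (1.3 equiv), THF, 0 °C to rt; then H2O, rt; reversed-phase chromatography
Reagents that add atoms: none
Why: Regioselective alcoholysis of the cyclic anhydride: the primary alcohol should attack the carbonyl next to the electron-withdrawing trifluoroacetoxy group and give the 1-ester with the 4-carboxyl free; carboxylic acids are tolerated because the product of the opening is itself an acid, and water then hydrolyses the labile trifluoroacetate.

Compound list
1 | 12-bromododecanoic acid | OC(=O)CCCCCCCCCCCBr | starting material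
2 | benzyl alcohol | OCc1ccccc1 | starting material
3 | 12-(benzyloxy)dodecanoic acid | OC(=O)CCCCCCCCCCCOCc1ccccc1 | intermediate
4 | 2-methylpropane-2-thiol | CC(C)(C)S | starting material
5 | S-tert-butyl 12-(benzyloxy)dodecanethioate | CC(C)(C)SC(=O)CCCCCCCCCCCOCc1ccccc1 | intermediate
6 | (Z)-{[12-(benzyloxy)-1-(tert-butylsulfanyl)dodec-1-en-1-yl]oxy}trimethylsilane | C[Si](C)(C)O/C(SC(C)(C)C)=C/CCCCCCCCCCOCc1ccccc1 | intermediate
7 | sodium 4-(methylsulfanyl)-2-oxobutanoate | CSCCC(=O)C(=O)[O-].[Na+] | starting material
8 | benzyl bromide | BrCc1ccccc1 | starting material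
9 | benzyl 4-(methylsulfanyl)-2-oxobutanoate | CSCCC(=O)C(=O)OCc1ccccc1 | intermediate
10 | benzyl (2S,3S)-13-(benzyloxy)-3-[(tert-butylsulfanyl)carbonyl]-2-[2-(methylsulfanyl)ethyl]-2-[(trimethylsilyl)oxy]tridecanoate | c1ccccc1COCCCCCCCCCC[C@H](C(=O)SC(C)(C)C)[C@](O[Si](C)(C)C)(C(=O)OCc1ccccc1)CCSC | intermediate
11 | benzyl (2S,3S)-13-(benzyloxy)-3-[(tert-butylsulfanyl)carbonyl]-2-hydroxy-2-[2-(methylsulfanyl)ethyl]tridecanoate | c1ccccc1COCCCCCCCCCC[C@H](C(=O)SC(C)(C)C)[C@](O)(C(=O)OCc1ccccc1)CCSC | intermediate
12 | benzyl (2S,3S)-13-(benzyloxy)-3-[(tert-butylsulfanyl)carbonyl]-2-hydroxy-2-[2-(methanesulfinyl)ethyl]tridecanoate (both configurations at sulfur) | c1ccccc1COCCCCCCCCCC[C@H](C(=O)SC(C)(C)C)[C@](O)(C(=O)OCc1ccccc1)CCS(C)=O | intermediate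
13 | benzyl (2S,3S)-13-(benzyloxy)-3-[(tert-butylsulfanyl)carbonyl]-2-ethenyl-2-hydroxytridecanoate | c1ccccc1COCCCCCCCCCC[C@H](C(=O)SC(C)(C)C)[C@](O)(C(=O)OCc1ccccc1)C=C | intermediate
14 | dibenzyl (2S,3S)-3-[10-(benzyloxy)decyl]-2-ethenyl-2-hydroxybutanedioate | c1ccccc1COCCCCCCCCCC[C@H](C(=O)OCc1ccccc1)[C@](O)(C(=O)OCc1ccccc1)C=C | intermediate
15 | alkoxycarbonylpalladium hydride Pd(H)(CO2R)(dppb) formed from 14, R being the carbinol residue of 14 (the diphosphine is left out of the SMILES) | c1ccccc1COCCCCCCCCCC[C@H](C(=O)OCc1ccccc1)[C@](OC(=O)[PdH])(C(=O)OCc1ccccc1)C=C | intermediate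
16 | benzyl (2S)-2-[(2S)-1,12-bis(benzyloxy)-1-oxododecan-2-yl]-5-oxooxolane-2-carboxylate | c1ccccc1COCCCCCCCCCC[C@H](C(=O)OCc1ccccc1)[C@]1(C(=O)OCc2ccccc2)CCC(=O)O1 | intermediate
17 | (2S)-2-[(1S)-1-carboxy-11-hydroxyundecyl]-5-oxooxolane-2-carboxylic acid | OCCCCCCCCCC[C@H](C(=O)O)[C@]1(C(=O)O)CCC(=O)O1 | intermediate
18 | (R)-malic acid | OC(=O)C[C@@H](O)C(=O)O | starting material
19 | (3R)-2,5-dioxooxolan-3-yl 2,2,2-trifluoroacetate | O=C1C[C@@H](OC(=O)C(F)(F)F)C(=O)O1 | intermediate
20 | (2S)-2-[(1S)-1-carboxy-11-{[(2R)-3-carboxy-2-(trifluoroacetoxy)propanoyl]oxy}undecyl]-5-oxooxolane-2-carboxylic acid | OC(=O)C[C@@H](OC(=O)C(F)(F)F)C(=O)OCCCCCCCCCC[C@H](C(=O)O)[C@]1(C(=O)O)CCC(=O)O1 | intermediate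
21 | (2S)-2-[(1S)-1-carboxy-11-{[(2R)-3-carboxy-2-hydroxypropanoyl]oxy}undecyl]-5-oxooxolane-2-carboxylic acid | O=C(O)C[C@@H](O)C(=O)OCCCCCCCCCC[C@H](C(=O)O)[C@]1(C(=O)O)CCC(=O)O1 | target

Total step count: 12. Longest linear sequence: 10 steps (1, 2, 3, 5, 6, 7, 8, 9, 10, 12).

Steps most likely to fail

Step 9. The hindered, electron-poor tertiary hydroxyl may not enter the alkoxycarbonyl pathway, so that no carbonylative closure takes place and hydrogenation of the vinyl group or ionisation of the allylic C–O bond takes over. The fallback sets out from 14 and comes back at 16. Hydroformylation with Rh(acac)(CO)2 and Xantphos under CO/H2 (1:1, 20 bar) in toluene at 80 °C should place the formyl carbon on C4, and the aldehyde is trapped by O1 as the lactol benzyl (2S)-2-[(2S)-1,12-bis(benzyloxy)-1-oxododecan-2-yl]-5-hydroxyoxolane-2-carboxylate F1 (anomer mixture). Oxidation of the lactol with TEMPO (cat.) and PhI(OAc)2 in CH2Cl2 then gives 16.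

Step 5. The thioether of 9 may compete with the 1,2-dicarbonyl chelate for divalent copper, which would stall turnover or erode facial and syn selectivity. The fallback sets out from 6 and comes back at 13, and it makes steps 4, 6 and 7 unnecessary. Ethynyltrimethylsilane is lithiated with n-BuLi to lithium (trimethylsilyl)acetylide F2, which is acylated with dibenzyl oxalate (THF, −78 °C) to benzyl 2-oxo-4-(trimethylsilyl)but-3-ynoate F3. The same Cu(OTf)2/(S,S)-tBu-box aldol of 6 with this sulfur-free keto ester should give benzyl (2R,3S)-13-(benzyloxy)-3-[(tert-butylsulfanyl)carbonyl]-2-[(trimethylsilyl)ethynyl]-2-[(trimethylsilyl)oxy]tridecanoate F4. Bu4NF buffered with AcOH in THF removes both silyl groups to give benzyl (2R,3S)-13-(benzyloxy)-3-[(tert-butylsulfanyl)carbonyl]-2-ethynyl-2-hydroxytridecanoate F5. Semihydrogenation (H2, Pd/CaCO3 poisoned with Pb(OAc)2, quinoline, EtOAc) then gives 13. The spatial arrangement at C2 is the same throughout; the descriptor reads R in the alkynes only because alkynyl outranks C3.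

Step 8. Alcoholysis at the α-branched acyl carbon may stall, or the neighbouring tertiary hydroxyl may close a β-lactone faster than benzyl alcohol arrives. The fallback sets out from 13 and comes back at 14. LiOH in aqueous THF at 0 °C hydrolyses the thioester and the benzyl ester to (2S,3S)-3-[10-(benzyloxy)decyl]-2-ethenyl-2-hydroxybutanedioic acid F6. Double O-alkylation of the dicarboxylate with benzyl bromide 8 and Cs2CO3 in DMF at rt then gives 14.

Further compounds
F1 | step 9 | benzyl (2S)-2-[(2S)-1,12-bis(benzyloxy)-1-oxododecan-2-yl]-5-hydroxyoxolane-2-carboxylate (anomer mixture) | c1ccccc1COCCCCCCCCCC[C@H](C(=O)OCc1ccccc1)[C@]1(C(=O)OCc2ccccc2)CCC(O)O1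
F2 | step 5 | lithium (trimethylsilyl)acetylide | [Li]C#C[Si](C)(C)C
F3 | step 5 | benzyl 2-oxo-4-(trimethylsilyl)but-3-ynoate | C[Si](C)(C)C#CC(=O)C(=O)OCc1ccccc1
F4 | step 5 | benzyl (2R,3S)-13-(benzyloxy)-3-[(tert-butylsulfanyl)carbonyl]-2-[(trimethylsilyl)ethynyl]-2-[(trimethylsilyl)oxy]tridecanoate | c1ccccc1COCCCCCCCCCC[C@H](C(=O)SC(C)(C)C)[C@](O[Si](C)(C)C)(C(=O)OCc1ccccc1)C#C[Si](C)(C)C
F5 | step 5 | benzyl (2R,3S)-13-(benzyloxy)-3-[(tert-butylsulfanyl)carbonyl]-2-ethynyl-2-hydroxytridecanoate | c1ccccc1COCCCCCCCCCC[C@H](C(=O)SC(C)(C)C)[C@](O)(C(=O)OCc1ccccc1)C#C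
F6 | step 8 | (2S,3S)-3-[10-(benzyloxy)decyl]-2-ethenyl-2-hydroxybutanedioic acid | c1ccccc1COCCCCCCCCCC[C@H](C(=O)O)[C@](O)(C(=O)O)C=C
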